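Ring B carries oxygen at C2' and C4', a 1,3-pattern that betrays two former carbonyl carbons of a linear keto ester; the C5' methoxy sits next to one of them. Everything rests on cutting C3'–C4' and forming ring B last, on a finished chromone (rings A and C). The precursor 18 is a hex-3-enoate hung from chromone C2 through its C4: a methyl ketone at one end, an α-methoxy methyl ester at the other, a Z alkene holding both ends on the same side. Methoxide closes the six-membered ring by intramolecular Claisen acylation, and the enedione formed tautomerises at once to the 2',4'-dihydroxy-5'-methoxyphenyl ring of 20. Regioselective methylation of the C4' hydroxyl completes the target.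

Key step: step 7

Assumption: 18 is drawn and named as the Z isomer with the C3=C4 alkene; its E isomer and its C2=C3 tautomers (α-methoxyacrylate or dienol) share one conjugate base, so material of mixed geometry or tautomer content is taken into step 7 unchanged.

Step 1
Reactants: 1 1,2,3-trimethoxybenzene; 2 N,2-dimethoxy-N-methylacetamide
Product: 4 2-methoxy-1-(2,3,4-trimethoxyphenyl)ethan-1-one, via 2,3,4-trimethoxyphenyllithium 3 (not isolated)
Conditions: n-BuLi, TMEDA, THF, 0 °C; then 2, −78 °C to 0 °C; 1 M HCl
Reagents that add atoms: none
Why: Directed ortho-lithiation can only take place at the equivalent C4/C6 positions beside an outer methoxy group, and the Weinreb ketone synthesis should deliver the ketone without over-addition while avoiding a Lewis acid acylation with methoxyacetyl chloride, whose acylium ion is prone to lose CO.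

Step 2
Reactants: 4 2-methoxy-1-(2,3,4-trimethoxyphenyl)ethan-1-one
Product: 6 1-(2-hydroxy-3,4-dimethoxyphenyl)-2-methoxyethan-1-one, via aryloxydichloroborane 5 (not isolated)
Conditions: BCl3 (1.2 equiv), CH2Cl2, −78 °C to 0 °C; H2O
Reagents that add atoms: none
Why: Chelation-directed aryl methyl ether cleavage, in which BCl3 bound to the ketone oxygen reaches only the ortho methoxy group and chloride removes its methyl within a six-membered boron chelate, whereas the remote aryl ethers and the aliphatic ether (a poorer leaving group) should stay intact.

Step 3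
Reactants: 6 1-(2-hydroxy-3,4-dimethoxyphenyl)-2-methoxyethan-1-one; 7 acetic anhydride
Product: 10 3,7,8-trimethoxy-2-methyl-4H-chromen-4-one, via aryl acetate 8 (not isolated), via 1,3-diketone 9 (not isolated)
Conditions: Ac2O (excess), NaOAc, reflux, 140 °C; then H2O
Reagents that add atoms: none
Why: Kostanecki–Robinson chromone synthesis (O-acetylation, base-induced O-to-C acyl shift onto the methoxy-bearing methylene, cyclodehydration), a sequence that steers ω-methoxy-2-hydroxyacetophenones to 3-methoxy-2-methylchromones rather than coumarins and to which all aryl ethers are inert.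

Step 4
Reactants: 10 3,7,8-trimethoxy-2-methyl-4H-chromen-4-one; 11 N-methoxy-N-methylacetamide
Product: 13 1-(3,7,8-trimethoxy-4-oxo-4H-chromen-2-yl)propan-2-one, via 2-(lithiomethyl)chromone 12 (not isolated)
Conditions: LiN(i-Pr)2 (commercial solution, 1.1 equiv), THF, −78 °C; then 11, −78 °C to 0 °C; 1 M HCl
Reagents that add atoms: none
Why: The 2-methyl group is the γ-position of a vinylogous ester and, with C3 blocked by methoxy, the only acidic site, so lateral lithiation followed by Weinreb acylation should give the ketone, which is released only at the quench and therefore cannot protonate unreacted 12.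

Step 5
Reactants: 14 methyl methoxyacetate; 15 methyl formate
Product: 17 methyl 2-methoxy-3-oxopropanoate, via sodium enolate 16 (not isolated)
Conditions: 15 (3 equiv), NaOMe (1.1 equiv), THF, 0 °C to rt; then cold 1 M HCl, extraction, used crude at once
Reagents that add atoms: none
Why: Crossed Claisen condensation in which the non-enolisable and more electrophilic formate is the acceptor in excess and formation of the stabilised enolate 16 drives the equilibrium, the α-carbon of 17 being racemic and configurationally labile through its predominant enol form.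

Step 6
Reactants: 13 1-(3,7,8-trimethoxy-4-oxo-4H-chromen-2-yl)propan-2-one; 17 methyl 2-methoxy-3-oxopropanoate
Product: 18 methyl (Z)-2-methoxy-5-oxo-4-(3,7,8-trimethoxy-4-oxo-4H-chromen-2-yl)hex-3-enoate (racemic at C2)
Conditions: piperidine (0.2 equiv), AcOH (0.5 equiv), toluene, 4 Å molecular sieves, 40 °C
Reagents that add atoms: none
Why: Knoevenagel condensation in which the methylene of 13, flanked by the acetyl group and the vinylogous acyl carbon C2 of the chromone, adds to the iminium ion that piperidinium acetate makes from the formyl ester (the way hydroxymethylene carbonyl compounds condense with active methylene partners), loss of the amine placing the alkene at C3=C4, while C2 stays racemic and the alkene geometry needs no control because step 7 equilibrates it.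

Step 7
Reactants: 18 methyl (Z)-2-methoxy-5-oxo-4-(3,7,8-trimethoxy-4-oxo-4H-chromen-2-yl)hex-3-enoate
Product: 20 2-(2,4-dihydroxy-5-methoxyphenyl)-3,7,8-trimethoxy-4H-chromen-4-one, via cyclohexenedione 19 (not isolated)
Conditions: NaOMe (4 equiv), dry MeOH–THF, 65 °C, Ar, dilute; then 1 M HCl, 0 °C
Reagents that add atoms: none
Why: Methoxide first removes the highly acidic C2–H of 18, giving a delocalised anion in which the C3–C4 bond rotates (so E and Z material converge) and from which closure through the ketone oxygen to a 2-pyranone is undone again by methoxide. Proton exchange with methanol keeps a small share of the isomeric C6 methyl ketone enolate available, expected to be of the same order as the enolate share in an ordinary alkoxide-mediated Dieckmann reaction, and in this isomer the α-methoxy ester is not enolised and is inductively activated. C6 attacks the ester carbonyl C1 in a favoured 6-(enolendo)-exo-trig closure, methoxide leaves, and the C3'–C4' bond and ring B stand as enedione 19. Two keto–enol shifts (at C3' and C5') turn 19 into the benzene ring, which is held as its bis-phenoxide, so this exit is irreversible and should drain the equilibria, which answers the required chemoselectivity between the two carbanion sites. The closest known reaction type is the intramolecular Claisen (Dieckmann-type) cycloaromatisation of 5-oxohexenoates, including those released from 6-methyl-2-pyranones by methoxide, to resorcinols and phloroglucinol ethers. No stereocentre is created (racemic C2 becomes planar C5'), the charge spread into the chromone shields its C2 against methoxide, and argon protects the electron-rich phenoxide from air.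

Step 8
Reactants: 20 2-(2,4-dihydroxy-5-methoxyphenyl)-3,7,8-trimethoxy-4H-chromen-4-one
Product: 21 2-(2-hydroxy-4,5-dimethoxyphenyl)-3,7,8-trimethoxy-4H-chromen-4-one
Conditions: MeI (1.0 equiv), K2CO3 (1.0 equiv), acetone, 0 °C to rt, Ar
Reagents that add atoms: iodomethane CI
Why: Williamson etherification under substrate control, since with one equivalent of base the phenoxide should sit on the C4' oxygen (para to the electron-poor chromone C2, flanked only by H and OMe) while the C2' hydroxyl is buried beside the twisted 3-methoxychromone and hydrogen-bonded to its oxygens, and the phenolic target can be parted from any neutral dimethyl ether by extraction into aqueous NaOH.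

Compound list
1 | 1,2,3-trimethoxybenzene | COc1cccc(OC)c1OC | starting material
2 | N,2-dimethoxy-N-methylacetamide | COCC(=O)N(C)OC | starting material
3 | 2,3,4-trimethoxyphenyllithium | [Li]c1ccc(OC)c(OC)c1OC | intermediate
4 | 2-methoxy-1-(2,3,4-trimethoxyphenyl)ethan-1-one | COCC(=O)c1ccc(OC)c(OC)c1OC | intermediate
5 | dichloro[6-(methoxyacetyl)-2,3-dimethoxyphenoxy]borane | COCC(=O)c1ccc(OC)c(OC)c1OB(Cl)Cl | intermediate
6 | 1-(2-hydroxy-3,4-dimethoxyphenyl)-2-methoxyethan-1-one | COCC(=O)c1ccc(OC)c(OC)c1O | intermediate
7 | acetic anhydride | CC(=O)OC(C)=O | starting material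
8 | 6-(methoxyacetyl)-2,3-dimethoxyphenyl acetate | COCC(=O)c1ccc(OC)c(OC)c1OC(C)=O | intermediate
9 | 1-(2-hydroxy-3,4-dimethoxyphenyl)-2-methoxybutane-1,3-dione (racemic) | COC(C(C)=O)C(=O)c1ccc(OC)c(OC)c1O | intermediate
10 | 3,7,8-trimethoxy-2-methyl-4H-chromen-4-one | COc1c(C)oc2c(OC)c(OC)ccc2c1=O | intermediate
11 | N-methoxy-N-methylacetamide | CC(=O)N(C)OC | starting material
12 | [(3,7,8-trimethoxy-4-oxo-4H-chromen-2-yl)methyl]lithium | [Li]Cc1oc2c(OC)c(OC)ccc2c(=O)c1OC | intermediate
13 | 1-(3,7,8-trimethoxy-4-oxo-4H-chromen-2-yl)propan-2-one | CC(=O)Cc1oc2c(OC)c(OC)ccc2c(=O)c1OC | intermediate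
14 | methyl methoxyacetate | COCC(=O)OC | starting material
15 | methyl formate | COC=O | starting material
16 | sodium 2,3-dimethoxy-3-oxoprop-1-en-1-olate (geometry not defined) | [Na+].[O-]C=C(OC)C(=O)OC | intermediate
17 | methyl 2-methoxy-3-oxopropanoate (racemic, mainly enol) | COC(=O)C(OC)C=O | intermediate
18 | methyl (Z)-2-methoxy-5-oxo-4-(3,7,8-trimethoxy-4-oxo-4H-chromen-2-yl)hex-3-enoate (racemic at C2) | COC(=O)C(OC)/C=C(\C(C)=O)c1oc2c(OC)c(OC)ccc2c(=O)c1OC | intermediate
19 | 6-methoxy-4-(3,7,8-trimethoxy-4-oxo-4H-chromen-2-yl)cyclohex-4-ene-1,3-dione (racemic) | COC1C=C(C(=O)CC1=O)c1oc2c(OC)c(OC)ccc2c(=O)c1OC | intermediate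
20 | 2-(2,4-dihydroxy-5-methoxyphenyl)-3,7,8-trimethoxy-4H-chromen-4-one | COc1cc(-c2oc3c(OC)c(OC)ccc3c(=O)c2OC)c(O)cc1O | intermediate
21 | 2-(2-hydroxy-4,5-dimethoxyphenyl)-3,7,8-trimethoxy-4H-chromen-4-one | COc1cc(O)c(-c2oc3c(OC)c(OC)ccc3c(=O)c2OC)cc1OC | target

Total step count: 8
Longest linear sequence: 7 (steps 1, 2, 3, 4, 6, 7, 8; step 5 is a side branch)

Steps most likely to fail

Risk 1, step 7. The substrate may simply rest as its stabilised anion. Ring closure through carbon could then be outrun by slow removal of the acetyl group by methoxide (retro-Claisen cleavage) or by oxidation of the electron-rich anions.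
- The fallback sets out from 18 and comes back at 20. It lowers the oxidation level first, so that the ester is no longer conjugated with the resting anion.
- Conjugate reduction of the doubly activated C3=C4 alkene with diethyl 2,6-dimethyl-1,4-dihydropyridine-3,5-dicarboxylate (Hantzsch ester) in warm toluene should give methyl 2-methoxy-5-oxo-4-(3,7,8-trimethoxy-4-oxo-4H-chromen-2-yl)hexanoate F1.
- KOt-Bu in THF then effects the textbook Claisen closure of a δ-keto ester. It forms the same C3'–C4' bond and gives 4-methoxy-6-(3,7,8-trimethoxy-4-oxo-4H-chromen-2-yl)cyclohexane-1,3-dione F2.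
- One equivalent of DDQ in dioxane dehydrogenates F2 across C1'–C6', and tautomerisation delivers 20.

Risk 2, step 6. The formyl ester may stay parked as its enol or as the enamine formed with the catalyst. Condensation would then be slow, and self-condensation or premature lactonisation of the product could take over.
- The fallback sets out from 13 and 14 and comes back at 18.
- Heating 14 with tert-butoxybis(dimethylamino)methane should give methyl (Z)-3-(dimethylamino)-2-methoxyacrylate F3.
- F3 and 13 in refluxing AcOH should undergo the established replacement of a dimethylamino group by an active methylene carbon, followed by enol lactonisation. The product is 3-methoxy-6-methyl-5-(3,7,8-trimethoxy-4-oxo-4H-chromen-2-yl)-2H-pyran-2-one F4, a robust storage form of the same carbon chain.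
- NaOMe in MeOH opens the lactone to the sodium salt of 18, which is the species that enters step 7.

Risk 3, step 8. Discrimination between the two phenols may be insufficient, so that both oxygens or the wrong one are methylated.
- The fallback sets out from 20 and comes back at 21. It amplifies the steric difference with a bulky silyl group and caps C2' temporarily.
- i-Pr3SiCl and imidazole in DMF should silylate only the open C4' hydroxyl and give 2-[2-hydroxy-5-methoxy-4-(triisopropylsilyloxy)phenyl]-3,7,8-trimethoxy-4H-chromen-4-one F5. A wrong isomer can be desilylated and recycled.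
- BnBr and K2CO3 in acetone give 2-[2-(benzyloxy)-5-methoxy-4-(triisopropylsilyloxy)phenyl]-3,7,8-trimethoxy-4H-chromen-4-one F6.
- n-Bu4NF followed by MeI in THF exchanges silyl for methyl and gives 2-[2-(benzyloxy)-4,5-dimethoxyphenyl]-3,7,8-trimethoxy-4H-chromen-4-one F7.
- H2 over Pd/C in EtOAc removes the benzyl group and gives 21.

Further compounds
F1 | step 7 | methyl 2-methoxy-5-oxo-4-(3,7,8-trimethoxy-4-oxo-4H-chromen-2-yl)hexanoate (mixture of diastereomers) | COC(=O)C(OC)CC(C(C)=O)c1oc2c(OC)c(OC)ccc2c(=O)c1OC
F2 | step 7 | 4-methoxy-6-(3,7,8-trimethoxy-4-oxo-4H-chromen-2-yl)cyclohexane-1,3-dione (mixture of diastereomers) | COC1CC(C(=O)CC1=O)c1oc2c(OC)c(OC)ccc2c(=O)c1OC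
F3 | step 6 | methyl (Z)-3-(dimethylamino)-2-methoxyacrylate | COC(=O)/C(OC)=C/N(C)C
F4 | step 6 | 3-methoxy-6-methyl-5-(3,7,8-trimethoxy-4-oxo-4H-chromen-2-yl)-2H-pyran-2-one | COc1cc(-c2oc3c(OC)c(OC)ccc3c(=O)c2OC)c(C)oc1=O
F5 | step 8 | 2-[2-hydroxy-5-methoxy-4-(triisopropylsilyloxy)phenyl]-3,7,8-trimethoxy-4H-chromen-4-one | COc1cc(-c2oc3c(OC)c(OC)ccc3c(=O)c2OC)c(O)cc1O[Si](C(C)C)(C(C)C)C(C)C
F6 | step 8 | 2-[2-(benzyloxy)-5-methoxy-4-(triisopropylsilyloxy)phenyl]-3,7,8-trimethoxy-4H-chromen-4-one | COc1cc(-c2oc3c(OC)c(OC)ccc3c(=O)c2OC)c(OCc2ccccc2)cc1O[Si](C(C)C)(C(C)C)C(C)C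
F7 | step 8 | 2-[2-(benzyloxy)-4,5-dimethoxyphenyl]-3,7,8-trimethoxy-4H-chromen-4-one | COc1cc(OCc2ccccc2)c(-c2oc3c(OC)c(OC)ccc3c(=O)c2OC)cc1OC
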